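**Retrosynthetic overview**

- Numbering: C1–C2 = ArCH2CH2 (Ar = 3,4-dimethoxyphenyl), C3 = CH(OAc) with oxygen O3, C4 = CH2, C5 = CH(OH) with oxygen O5, C6–C10 = pentyl. The target is (3S,5S), with O3 and O5 anti.
- Feature: O3, the acetyl carbonyl carbon with its CH3, and C3–C4–C5–C6 are the ring atoms (plus the 6-methyl) of a 6-methyl-2,3-dihydro-4H-pyran-4-one (ring O1 = O3, ring C2 = C3, ring C3 = C4, ring C4 = C5, ring C5 = C6, ring C6 = acetyl carbon). Cleaving the ring enol ether C=C therefore leaves the acetyl group on O3 and an aldehyde at C6.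
- Disconnections, backwards: C6=C7 (Wittig, then hydrogenation); the C6/acetyl-carbon double bond (ozonolysis); C5–H (cis-selective ketone reduction); C3–C4 and O3–C(acetyl) (catalytic asymmetric hetero-Diels–Alder-type aldol–cyclisation of 3-(3,4-dimethoxyphenyl)propanal with a methyl-bearing silyloxy diene).
- Rings: the dihydropyranone is the only ring made (step 3) and it is opened again in step 6; the arene is purchased.

Key step: step 3

Remark on the chemistry: (R)-BINOL is specified on the expectation that its titanium complex delivers the nucleophile to the Re face of an unbranched aliphatic aldehyde, which corresponds to (S) at C3. The configuration of 7 should be confirmed (Mosher ester analysis of 8), and (S)-BINOL used instead if the sense proves opposite.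

**Step 1**
Reactants: 1 3-(3,4-dimethoxyphenyl)propan-1-ol
Product: 2 3-(3,4-dimethoxyphenyl)propanal
Conditions: TEMPO (2,2,6,6-tetramethylpiperidin-1-oxyl, 10 mol%), PhI(OAc)2 (1.1 equiv), CH2Cl2, rt
Reagents that add atoms: none
Why: Oxoammonium-mediated (TEMPO) oxidation of an unhindered primary alcohol should stop at the aldehyde and leave the dimethoxybenzene ring untouched.

**Step 2**
Reactants: 3 (E)-4-methoxypent-3-en-2-one
Product: 5 (E)-4-methoxy-2-(trimethylsilyloxy)penta-1,3-diene, via lithium dienolate 4 (not isolated)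
Conditions: LiN(i-Pr)2 (1.1 equiv), THF, −78 °C; then Me3SiCl, −78 °C → rt; non-aqueous work-up, distillation
Reagents that add atoms: chlorotrimethylsilane, C[Si](C)(C)Cl
Why: Kinetic deprotonation of the vinylogous ester by the hindered amide base should occur at the methyl group next to the carbonyl, and O-silylation of the dienolate (silyl enol ether formation) gives the diene with the enol ether geometry of 3 retained.

**Step 3**
Reactants: 2 3-(3,4-dimethoxyphenyl)propanal; 5 (E)-4-methoxy-2-(trimethylsilyloxy)penta-1,3-diene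
Product: 7 (S)-2-[2-(3,4-dimethoxyphenyl)ethyl]-6-methyl-2,3-dihydro-4H-pyran-4-one, via silylated aldol adduct 6 (not isolated)
Conditions: (R)-1,1'-bi-2-naphthol ((R)-BINOL, 20 mol%), Ti(OiPr)4 (10 mol%), CF3CO2H (cat.), 4 Å MS, Et2O, −20 °C; then CF3CO2H, CH2Cl2, 0 °C; NaHCO3 work-up
Reagents that add atoms: none
Why: The aldehyde is bound and activated by the chiral titanium BINOLate, and the unsubstituted CH2 terminus of the electron-rich diene adds to its carbonyl carbon (C3) in a Mukaiyama aldol addition with silyl transfer to the aldolate oxygen, giving 6; CF3CO2H then frees that oxygen, which adds to the methoxy-bearing carbon of the vinylogous ester and expels methanol. The closest known reaction type is the BINOL–titanium-catalysed formal hetero-Diels–Alder reaction of 1-methoxy-3-silyloxybutadienes with aldehydes, run as aldol addition followed by acid cyclisation, a stepwise course that does not need the s-cis diene conformation disfavoured by the inside methyl group. The single ring is closed by a 6-endo-trig oxa-conjugate addition followed by elimination, a net addition–elimination at the vinylogous ester carbon. The one new stereocentre (C3, ring C2) is set by the catalyst alone, attack on the Re face of the aldehyde corresponding to (S). The step needs attack through the diene CH2 terminus and clean enantioface discrimination; the first is secured by the polarisation of the silyl dienol ether, the second by the unbranched aldehyde being the only Lewis-basic electrophile, since the dimethoxybenzene ring does not compete for titanium.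

**Step 4**
Reactants: 7 (S)-2-[2-(3,4-dimethoxyphenyl)ethyl]-6-methyl-2,3-dihydro-4H-pyran-4-one
Product: 8 (2S,4R)-2-[2-(3,4-dimethoxyphenyl)ethyl]-6-methyl-3,4-dihydro-2H-pyran-4-ol (2,4-cis)
Conditions: NaBH4, CeCl3·7H2O, MeOH, −78 → −40 °C; NaHCO3 work-up
Reagents that add atoms: none
Why: In this Luche 1,2-reduction hydride should add along the axial trajectory to the half-chair that carries the C2 side chain pseudo-equatorially, so the new hydroxyl (O5) becomes pseudo-equatorial and cis to the side chain, which is the anti O3/O5 relationship of the open chain.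

**Step 5**
Reactants: 8 (2S,4R)-2-[2-(3,4-dimethoxyphenyl)ethyl]-6-methyl-3,4-dihydro-2H-pyran-4-ol
Product: 9 tert-butyl{[(2S,4R)-2-[2-(3,4-dimethoxyphenyl)ethyl]-6-methyl-3,4-dihydro-2H-pyran-4-yl]oxy}dimethylsilane
Conditions: t-BuMe2SiCl, imidazole, DMF, rt
Reagents that add atoms: tert-butyldimethylsilyl chloride, CC(C)(C)[Si](C)(C)Cl
Why: Silyl ether formation under basic conditions protects O5 without ionising the acid-labile allylic alcohol next to the enol ether, and later keeps the acetyl group from migrating from O3 to O5.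

**Step 6**
Reactants: 9 tert-butyl{[(2S,4R)-2-[2-(3,4-dimethoxyphenyl)ethyl]-6-methyl-3,4-dihydro-2H-pyran-4-yl]oxy}dimethylsilane
Product: 11 (3S,5R)-5-[(tert-butyldimethylsilyl)oxy]-1-(3,4-dimethoxyphenyl)-6-oxohexan-3-yl acetate, via methoxy hydroperoxide 10 (not isolated)
Conditions: O3, CH2Cl2/MeOH (4:1), NaHCO3, Sudan Red 7B as end-point indicator, −78 °C; then Me2S, −78 °C → rt
Reagents that add atoms: ozone, [O-][O+]=O
Why: In this ozonolysis the electron-rich enol ether should react far faster than the dimethoxybenzene ring, the carbonyl oxide formed at the non-oxygenated carbon (C6) is trapped by methanol as 10 and reduced by Me2S to the aldehyde, and the oxygenated carbon remains as the acetate carbonyl on O3, with no stereocentre touched.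

**Step 7**
Reactants: 11 (3S,5R)-5-[(tert-butyldimethylsilyl)oxy]-1-(3,4-dimethoxyphenyl)-6-oxohexan-3-yl acetate
Product: 12 (3S,5R,6Z)-5-[(tert-butyldimethylsilyl)oxy]-1-(3,4-dimethoxyphenyl)dec-6-en-3-yl acetate
Conditions: n-BuPPh3Br (1.3 equiv), NaN(SiMe3)2 (1.2 equiv), THF, 0 °C; then 11, −78 → 0 °C
Reagents that add atoms: butyltriphenylphosphonium bromide, CCCC[P+](c1ccccc1)(c1ccccc1)c1ccccc1.[Br-]
Why: Wittig olefination with a non-stabilised ylide at low temperature should outrun enolisation of the alpha-silyloxy aldehyde and attack on the acetate, and the alkene geometry (Z expected) is of no consequence because the double bond is hydrogenated next.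

**Step 8**
Reactants: 12 (3S,5R,6Z)-5-[(tert-butyldimethylsilyl)oxy]-1-(3,4-dimethoxyphenyl)dec-6-en-3-yl acetate
Product: 13 (3S,5S)-5-[(tert-butyldimethylsilyl)oxy]-1-(3,4-dimethoxyphenyl)decan-3-yl acetate
Conditions: H2 (1 atm), 10% Pd/C, EtOAc, rt
Reagents that add atoms: none
Why: Heterogeneous catalytic hydrogenation saturates the disubstituted alkene to complete the pentyl chain, and in ethyl acetate the silyl ether, the acetate and the arene are expected to persist.

**Step 9**
Reactants: 13 (3S,5S)-5-[(tert-butyldimethylsilyl)oxy]-1-(3,4-dimethoxyphenyl)decan-3-yl acetate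
Product: 14 (3S,5S)-1-(3,4-dimethoxyphenyl)-5-hydroxydecan-3-yl acetate (CNP0382730.1)
Conditions: HF·pyridine, pyridine, THF, 0 °C → rt
Reagents that add atoms: none
Why: Fluoride-mediated desilylation under buffered, mildly acidic conditions should cleave the secondary silyl ether without generating the alkoxide that would promote 1,3-migration or loss of the O3 acetate.

**Compound list**

1 | 3-(3,4-dimethoxyphenyl)propan-1-ol | OCCCc1ccc(OC)c(OC)c1 | starting material
2 | 3-(3,4-dimethoxyphenyl)propanal | O=CCCc1ccc(OC)c(OC)c1 | intermediate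
3 | (E)-4-methoxypent-3-en-2-one | C/C(OC)=C\C(C)=O | starting material
4 | lithium (E)-4-methoxypenta-1,3-dien-2-olate | C/C(OC)=C\C(=C)[O-].[Li+] | intermediate
5 | (E)-4-methoxy-2-(trimethylsilyloxy)penta-1,3-diene | C/C(OC)=C\C(=C)O[Si](C)(C)C | intermediate
6 | (2E,6S)-8-(3,4-dimethoxyphenyl)-2-methoxy-6-[(trimethylsilyl)oxy]oct-2-en-4-one | C/C(OC)=C\C(=O)C[C@H](CCc1ccc(OC)c(OC)c1)O[Si](C)(C)C | intermediate
7 | (S)-2-[2-(3,4-dimethoxyphenyl)ethyl]-6-methyl-2,3-dihydro-4H-pyran-4-one | O=C1C[C@H](CCc2ccc(OC)c(OC)c2)OC(C)=C1 | intermediate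
8 | (2S,4R)-2-[2-(3,4-dimethoxyphenyl)ethyl]-6-methyl-3,4-dihydro-2H-pyran-4-ol | CC1=C[C@H](O)C[C@H](CCc2ccc(OC)c(OC)c2)O1 | intermediate
9 | tert-butyl{[(2S,4R)-2-[2-(3,4-dimethoxyphenyl)ethyl]-6-methyl-3,4-dihydro-2H-pyran-4-yl]oxy}dimethylsilane | CC1=C[C@H](O[Si](C)(C)C(C)(C)C)C[C@H](CCc2ccc(OC)c(OC)c2)O1 | intermediate
10 | (3S,5R)-5-[(tert-butyldimethylsilyl)oxy]-1-(3,4-dimethoxyphenyl)-6-hydroperoxy-6-methoxyhexan-3-yl acetate (mixture at C6) | COC(OO)[C@H](O[Si](C)(C)C(C)(C)C)C[C@H](CCc1ccc(OC)c(OC)c1)OC(C)=O | intermediate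
11 | (3S,5R)-5-[(tert-butyldimethylsilyl)oxy]-1-(3,4-dimethoxyphenyl)-6-oxohexan-3-yl acetate | O=C[C@H](O[Si](C)(C)C(C)(C)C)C[C@H](CCc1ccc(OC)c(OC)c1)OC(C)=O | intermediate
12 | (3S,5R,6Z)-5-[(tert-butyldimethylsilyl)oxy]-1-(3,4-dimethoxyphenyl)dec-6-en-3-yl acetate | CCC/C=C\[C@H](O[Si](C)(C)C(C)(C)C)C[C@H](CCc1ccc(OC)c(OC)c1)OC(C)=O | intermediate
13 | (3S,5S)-5-[(tert-butyldimethylsilyl)oxy]-1-(3,4-dimethoxyphenyl)decan-3-yl acetate | CCCCC[C@H](O[Si](C)(C)C(C)(C)C)C[C@H](CCc1ccc(OC)c(OC)c1)OC(C)=O | intermediate
14 | (3S,5S)-1-(3,4-dimethoxyphenyl)-5-hydroxydecan-3-yl acetate | CCCCC[C@H](O)C[C@H](CCc1ccc(OC)c(OC)c1)OC(C)=O | target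

**Step count:** 9 steps in total. The longest linear sequence is 8 steps (1 → 2 → 7 → 8 → 9 → 11 → 12 → 13 → 14; the branch from 3 is equally long).

**Steps most likely to fail**

Step 3. What may go wrong is weak enantioface discrimination, slow addition, or incomplete addition–elimination ring closure with the methyl-bearing diene. The fallback sets out from 2 and comes back at 7:
- Roskamp homologation of 2 with ethyl diazoacetate and SnCl2 (cat.) in CH2Cl2 gives ethyl 5-(3,4-dimethoxyphenyl)-3-oxopentanoate F1.
- Noyori asymmetric hydrogenation with RuCl2[(S)-BINAP] and H2 in EtOH gives ethyl (S)-5-(3,4-dimethoxyphenyl)-3-hydroxypentanoate F2.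
- MeNH(OMe)·HCl with i-PrMgCl in THF converts it into the Weinreb amide (S)-5-(3,4-dimethoxyphenyl)-3-hydroxy-N-methoxy-N-methylpentanamide F3.
- Excess 1-propynylmagnesium bromide gives (S)-8-(3,4-dimethoxyphenyl)-6-hydroxyoct-2-yn-4-one F4.
- A 6-endo-dig oxa-conjugate cyclisation catalysed by Ph3PAuCl/AgOTf in CH2Cl2 closes the ring to 7.

Here the stereocentre comes from the hydrogenation catalyst and the ring from an ynone instead of a diene.

Step 6. What may go wrong is over-oxidation of the dimethoxybenzene ring by ozone, or degradation of the alpha-silyloxy aldehyde during peroxide reduction. The fallback sets out from 9 and comes back at 11. Dihydroxylation of the enol ether with OsO4 (cat.) and N-methylmorpholine N-oxide in acetone/water, expected from the face opposite the silyloxy group, gives the cyclic hemiketal diol (2R,3S,4R,6S)-4-[(tert-butyldimethylsilyl)oxy]-6-[2-(3,4-dimethoxyphenyl)ethyl]-2-methyltetrahydro-2H-pyran-2,3-diol F5. Glycol cleavage with Pb(OAc)4 in CH2Cl2 with pyridine at 0 °C then breaks the bond between the two hydroxylated carbons while the ring oxygen stays on the former hemiketal carbon, which gives the O3 acetate and the C6 aldehyde of 11.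

Step 7. What may go wrong is epimerisation at C5 (alpha to the aldehyde) or attack of the basic ylide on the acetate. The fallback sets out from 11 and comes back at 13. Non-basic Takai–Utimoto alkylidenation with 1,1-diiodobutane and CrCl2 in THF/DMF gives (3S,5R,6E)-5-[(tert-butyldimethylsilyl)oxy]-1-(3,4-dimethoxyphenyl)dec-6-en-3-yl acetate F6, which is hydrogenated under the conditions of step 8 to 13.

**Further compounds**

F1 | step 3 | ethyl 5-(3,4-dimethoxyphenyl)-3-oxopentanoate | CCOC(=O)CC(=O)CCc1ccc(OC)c(OC)c1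
F2 | step 3 | ethyl (S)-5-(3,4-dimethoxyphenyl)-3-hydroxypentanoate | CCOC(=O)C[C@H](CCc1ccc(OC)c(OC)c1)O
F3 | step 3 | (S)-5-(3,4-dimethoxyphenyl)-3-hydroxy-N-methoxy-N-methylpentanamide | CON(C)C(=O)C[C@H](CCc1ccc(OC)c(OC)c1)O
F4 | step 3 | (S)-8-(3,4-dimethoxyphenyl)-6-hydroxyoct-2-yn-4-one | CC#CC(=O)C[C@H](CCc1ccc(OC)c(OC)c1)O
F5 | step 6 | (2R,3S,4R,6S)-4-[(tert-butyldimethylsilyl)oxy]-6-[2-(3,4-dimethoxyphenyl)ethyl]-2-methyltetrahydro-2H-pyran-2,3-diol | C[C@]1(O)[C@@H](O)[C@H](O[Si](C)(C)C(C)(C)C)C[C@H](CCc2ccc(OC)c(OC)c2)O1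
F6 | step 7 | (3S,5R,6E)-5-[(tert-butyldimethylsilyl)oxy]-1-(3,4-dimethoxyphenyl)dec-6-en-3-yl acetate | CCC/C=C/[C@H](O[Si](C)(C)C(C)(C)C)C[C@H](CCc1ccc(OC)c(OC)c1)OC(C)=O
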